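At 40 h, the time of reading, the two substrate peaks together hold what has not reacted, and I reckoned that fraction of the charge first.

all flasks: left-handed substrate 0.10 M; right-handed substrate 0.10 M; gas 15 mM (held)
- blue: catalyst 2.4 mol%; run made earlier
- amber: catalyst 3.5 mol%; run made earlier
- flask: catalyst 4.7 mol%; time 40 h

- blue (time / h: left-handed product / %, right-handed product / %): 5.00: 36.2, 1.8; 10.0: 52.8, 1.6; 15.0: 61.5, 2.6; 20.0: 66.7, 3.5; 25.0: 73.5, 3.3; 30.0: 74.8, 2.6
- amber (time / h: left-handed product / %, right-handed product / %): 2.50: 29.8, 1.0; 4.00: 40.2, 0.1; 6.00: 48.9, 1.9; 10.0: 57.4, 1.8; 15.0: 66.2, 2.5; 20.0: 71.0, 4.0; 30.0: 79.6, 6.0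

(each reading ± 1 percentage point)

- excess of left-handed product over right-handed product in the product at 4.0 h
- excess of left-handed product over right-handed product in the product at 40 h
- part of the left-handed substrate and right-handed substrate charged together that has reacted at 40 h

- catalyst is single-handed; left-handed substrate and right-handed substrate are mirror images of each other, charged as a racemate, each of them at the stated concentration
- at the start none of the gas is in solution
- an excess is the difference of the two amounts in percent of their sum
- an excess is below zero if the other one leads

Left-handed product reached 79.6% of the charge in the amber run, past 0.5, so right-handed substrate had been turning into left-handed substrate: a dynamic kinetic resolution. From 15.0 h to 30.0 h the unreacted fraction of the blue run fell at 0.0309 h⁻¹. From 15.0 h to 30.0 h that of the amber run fell at 0.0518 h⁻¹. I took their mean, 0.0413 h⁻¹, as a reading.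

The amber rate read higher than the blue one, which spoke for counting catalyst. But the blue run at 20.0 h had less catalyst times hours than the amber run at 15.0 h, yet left 29.8% against 31.3%, a gap within the scatter. The readings pulled two ways, so I made a choice: for the tail I counted hours and assumed that this flask held at 30.0 h what the amber run held then.

My tail number, the mean rate times the hours beyond the last amber reading, was 0.413; I let the unreacted fraction shrink by exp(−N) over those hours. On that assumption the amber run's 14.4% gave my estimate of 9.53% left in this flask at 40 h, so 90.5% reacted.

One number was not enough, because it cannot tell the hands apart. The excess read 93.3% in the blue run and 86.0% in the amber run at 30.0 h, so I expected this flask below the amber figure at 40 h.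

The forecast gave excesses of 94.5% at 4.0 h and 88.5% at 40 h, and 96% reacted against my 90.5%, holding that "both reaction and racemisation appear to scale with catalyst".

The flask gave excesses of 95.2% at 4.0 h and 84.4% at 40 h, and 90.7% reacted.

    reagent + catalyst + left-handed substrate → catalyst + left-handed product (k = 9300 M⁻² h⁻¹)
    reagent + catalyst + right-handed substrate → catalyst + right-handed product (k = 110 M⁻² h⁻¹)
    left-handed substrate ⇌ right-handed substrate (k = 0.0410 h⁻¹)
    gas ⇌ reagent, rate k4*(csat - [reagent]) (kL = 6.90 h⁻¹)
    2 reagent → homo dimer (k = 1.40 M⁻¹ h⁻¹)

In this flask left-handed substrate at 40.0 h had a half-life of 1.1 h by reaction, shorter than the 17 h of its forward passing into right-handed substrate. In this flask 8.73% of right-handed substrate stood beside 0.559% of left-handed substrate.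

For the neighbour flask with 1.9 mol% of catalyst, I started from the run nearest in catalyst, the blue one, under the same assumption, and the same N gave 85.0% reacted; the computed neighbour reached 85.1%.

(The numbers in the tables were generated by integration for an exercise, and the scatter is random.)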